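**Plan**

- Cuts (flavone numbering): O7 is masked as a tert-butyl ether and the O8 methyl is added late. Ring A is cut at C8–C8a (electrocyclic bond) and C4a–C5 (carbonyl addition). Ring C is cut at O1–C8a and C2–C3.
- Pieces: dimethyl squarate (C5–C8 with their four oxygens), 3,4,5-trimethoxybenzoyl chloride (ring B and C2) and (E)-4-methoxybut-3-en-2-one (C3, C4, C4a, C8a).
- Forward order: ring B is bought. Ring C is closed as a 5-iodo-2-aryl-4-pyranone. The four-membered ring is attached at C4a by a Grignard addition. Ring A is formed last by thermal ring expansion, followed by O8-methylation and loss of the tert-butyl group.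
- Enabling feature: ring A carries oxygen on four adjacent carbons (C5, C6, C7, C8), the C4O4 unit of a squarate. Its other two carbons (C4a, C8a) are the C5=C6 double bond of the pyranone that already holds rings C and B.
- Stereochemistry: the target has no stereocenter. The carbinol carbon of the cyclobutenone adduct and C8a of a transient dienone are racemic and are erased when ring A aromatizes.

Key step: step 7

Remark on the chemistry: the iodination in step 1 is assumed to give the Z isomer (methoxy trans to acetyl); this geometry is destroyed in step 3, so the E isomer would serve equally.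

Remark on the chemistry: positions of the flavone are numbered O1, C2, C3, C4, C4a, C5–C8, C8a; the cyclobutenone is numbered from its carbonyl carbon (C1) to the carbinol carbon (C4).

**Route**

Step 1
Reactants: 1 (E)-4-methoxybut-3-en-2-one
Product: 2 (Z)-3-iodo-4-methoxybut-3-en-2-one
Conditions: I2 (1.5 equiv), pyridine/CH2Cl2 (1:1), 0 °C → rt, dark; aq. Na2S2O3
Reagents that add atoms: iodine, II
Why: Electrophilic α-iodination of an enone with I2/pyridine, in which the enol ether makes C3 the only nucleophilic carbon, iodine adds there and pyridine removes the C3 proton, the isomer with methoxy trans to the acetyl group being expected.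

Step 2
Reactants: 2 (Z)-3-iodo-4-methoxybut-3-en-2-one; 3 3,4,5-trimethoxybenzoyl chloride
Product: 5 (Z)-4-iodo-5-methoxy-1-(3,4,5-trimethoxyphenyl)pent-4-ene-1,3-dione, via lithium dienolate 4 (not isolated)
Conditions: 2 (2.0 equiv), LiN(SiMe3)2 (2.05 equiv), THF, –78 °C; then 3 (1.0 equiv), –78 → –40 °C; 1 M HCl
Reagents that add atoms: none
Why: Crossed Claisen C-acylation in which the amide base deprotonates the only enolizable position (the methyl group), the dienolate attacks the aroyl chloride at carbon, and the second equivalent of enolate takes up the acidic proton of the new 1,3-diketone so that acylation stops after one aroyl group.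

Step 3
Reactants: 5 (Z)-4-iodo-5-methoxy-1-(3,4,5-trimethoxyphenyl)pent-4-ene-1,3-dione
Product: 6 5-iodo-2-(3,4,5-trimethoxyphenyl)-4H-pyran-4-one
Conditions: CF3CO2H (2 equiv), CH2Cl2, rt
Reagents that add atoms: none
Why: Acid-mediated 6-endo oxa-Michael addition of the diketone enol oxygen to the β-methoxy enone followed by loss of methanol, the standard closure of 4-pyranones from 5-methoxypent-4-ene-1,3-diones, with the iodine as a spectator that ends next to the carbonyl.

Step 4
Reactants: 7 dimethyl squarate (3,4-dimethoxycyclobut-3-ene-1,2-dione)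
Product: 8 methyl hydrogen squarate (3-hydroxy-4-methoxycyclobut-3-ene-1,2-dione)
Conditions: NaOH (1.0 equiv), THF/H2O, 0 °C; then HCl (1.0 equiv), evaporate, extract with acetone
Reagents that add atoms: sodium hydroxide, [Na+].[OH-]
Why: Vinylogous ester saponification by addition–elimination of hydroxide, which should stop at the half ester because the delocalized squarate monoanion resists a second attack.

Step 5
Reactants: 8 methyl hydrogen squarate
Product: 9 3-tert-butoxy-4-methoxycyclobut-3-ene-1,2-dione
Conditions: tert-butyl 2,2,2-trichloroacetimidate (2 equiv), THF/cyclohexane, rt; filter; chromatography on Et3N-washed silica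
Reagents that add atoms: tert-butyl 2,2,2-trichloroacetimidate, CC(C)(C)OC(=N)C(Cl)(Cl)Cl
Why: Acid-promoted O-tert-butylation with a trichloroacetimidate as in the tert-butyl esterification of carboxylic acids, the strongly acidic half ester protonating the imidate and the ion pair collapsing at the vinylogous carboxylate oxygen (either oxygen gives the same 1,2-dione) with release of neutral trichloroacetamide.

Step 6
Reactants: 6 5-iodo-2-(3,4,5-trimethoxyphenyl)-4H-pyran-4-one; 9 3-tert-butoxy-4-methoxycyclobut-3-ene-1,2-dione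
Product: 11 racemic 2-tert-butoxy-4-hydroxy-3-methoxy-4-[4-oxo-6-(3,4,5-trimethoxyphenyl)-4H-pyran-3-yl]cyclobut-2-en-1-one, via pyranonylmagnesium chloride 10 (not isolated)
Conditions: 6, iPrMgCl·LiCl (1.05 equiv), THF, –78 °C, 20 min; cannulate into 9 (1.3 equiv), THF, –78 °C; sat. aq. NH4Cl at –78 °C
Reagents that add atoms: none
Why: Iodine–magnesium exchange of an α-iodo-β-alkoxy enone is fast at low temperature and gives a vinylmagnesium reagent that spares its own weakly electrophilic pyranone carbonyl, and its 1,2-addition to the squarate should go to the carbonyl flanked by the small methoxy-bearing carbon, which is also the carbonyl conjugated with the twisted, weaker-donating tert-butoxy group; the carbinol stereocenter forms racemic and is not needed.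

Step 7
Reactants: 11 racemic 2-tert-butoxy-4-hydroxy-3-methoxy-4-[4-oxo-6-(3,4,5-trimethoxyphenyl)-4H-pyran-3-yl]cyclobut-2-en-1-one
Product: 14 7-tert-butoxy-5,8-dihydroxy-6-methoxy-2-(3,4,5-trimethoxyphenyl)-4H-chromen-4-one, via dienylketene 12 (not isolated), via cyclohexadienone 13 (not isolated)
Conditions: toluene (0.02 M, degassed), Ar, 105 °C; cool and concentrate under Ar
Reagents that add atoms: none
Why: Heating opens the cyclobutenone by conrotatory four-electron electrocyclic cleavage of the C1–C4 bond, the hydroxyl donor rotating outward so that the pyranonyl group lies cis to the ketene in dienylketene 12. A thermal disrotatory six-electron electrocyclization then joins the ketene carbon (future C8) to pyranone C6 (future C8a) and closes the six-membered carbocycle, ring A, as dienone 13, whose C8a hydrogen shifts to oxygen to give the aromatic 5,8-hydroquinone. This is the Moore rearrangement of 4-aryl- and 4-alkenyl-4-hydroxycyclobutenones, with the pyranone C5=C6 bond in the role of the alkenyl group. No stereocenter survives, since the carbinol carbon of 11 and C8a of 13 both become sp2 on aromatization. The step needs outward rotation of the hydroxyl (the general torquoselectivity of a 4-oxygen donor), closure at one site only (C6 is the single open neighbour, the other being the C4 carbonyl carbon) and survival of the tert-butyl ether (neutral, acid-free, air-free medium at moderate temperature, the ether sitting on an enol and then an aryl carbon from which it does not ionize readily).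

Step 8
Reactants: 14 7-tert-butoxy-5,8-dihydroxy-6-methoxy-2-(3,4,5-trimethoxyphenyl)-4H-chromen-4-one
Product: 15 7-tert-butoxy-5-hydroxy-6,8-dimethoxy-2-(3,4,5-trimethoxyphenyl)-4H-chromen-4-one
Conditions: MeI (1.2 equiv), K2CO3 (1.5 equiv), acetone (degassed), Ar, rt
Reagents that add atoms: iodomethane, CI
Why: Williamson O-methylation that tells the two phenols apart, the 5-hydroxyl being locked in a six-membered hydrogen bond to the C4 carbonyl and staying protonated under K2CO3 so that only the 8-phenoxide is alkylated, as is usual for 5,8-dihydroxyflavones.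

Step 9
Reactants: 15 7-tert-butoxy-5-hydroxy-6,8-dimethoxy-2-(3,4,5-trimethoxyphenyl)-4H-chromen-4-one
Product: 16 5,7-dihydroxy-6,8-dimethoxy-2-(3,4,5-trimethoxyphenyl)-4H-chromen-4-one (5,7-dihydroxy-6,8,3',4',5'-pentamethoxyflavone)
Conditions: CF3CO2H/CH2Cl2 (1:4), 0 °C → rt
Reagents that add atoms: none
Why: Acidolysis of the aryl tert-butyl ether through the tert-butyl cation, lost as 2-methylpropene, under conditions to which the aryl methyl ethers, the chelated phenol and the pyranone are inert.

**Compound list**

1 | (E)-4-methoxybut-3-en-2-one | CO/C=C/C(C)=O | starting material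
2 | (Z)-3-iodo-4-methoxybut-3-en-2-one | CO/C=C(\I)C(C)=O | intermediate
3 | 3,4,5-trimethoxybenzoyl chloride | COc1cc(C(Cl)=O)cc(OC)c1OC | starting material
4 | lithium (Z)-3-iodo-4-methoxybuta-1,3-dien-2-olate | CO/C=C(\I)C(=C)O[Li] | intermediate (not isolated)
5 | (Z)-4-iodo-5-methoxy-1-(3,4,5-trimethoxyphenyl)pent-4-ene-1,3-dione | CO/C=C(\I)C(=O)CC(=O)c1cc(OC)c(OC)c(OC)c1 | intermediate
6 | 5-iodo-2-(3,4,5-trimethoxyphenyl)-4H-pyran-4-one | O=c1cc(-c2cc(OC)c(OC)c(OC)c2)occ1I | intermediate
7 | dimethyl squarate (3,4-dimethoxycyclobut-3-ene-1,2-dione) | COC1=C(OC)C(=O)C1=O | starting material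
8 | methyl hydrogen squarate (3-hydroxy-4-methoxycyclobut-3-ene-1,2-dione) | COC1=C(O)C(=O)C1=O | intermediate
9 | 3-tert-butoxy-4-methoxycyclobut-3-ene-1,2-dione | COC1=C(OC(C)(C)C)C(=O)C1=O | intermediate
10 | [4-oxo-6-(3,4,5-trimethoxyphenyl)-4H-pyran-3-yl]magnesium chloride (LiCl complex) | O=c1cc(-c2cc(OC)c(OC)c(OC)c2)occ1[Mg]Cl | intermediate (not isolated)
11 | racemic 2-tert-butoxy-4-hydroxy-3-methoxy-4-[4-oxo-6-(3,4,5-trimethoxyphenyl)-4H-pyran-3-yl]cyclobut-2-en-1-one | COC1=C(OC(C)(C)C)C(=O)C1(O)c1coc(-c2cc(OC)c(OC)c(OC)c2)cc1=O | intermediate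
12 | (Z)-2-tert-butoxy-4-hydroxy-3-methoxy-4-[4-oxo-6-(3,4,5-trimethoxyphenyl)-4H-pyran-3-yl]buta-1,3-dien-1-one (dienylketene) | O=C=C(OC(C)(C)C)/C(OC)=C(O)\c1coc(-c2cc(OC)c(OC)c(OC)c2)cc1=O | intermediate (not isolated)
13 | racemic 7-tert-butoxy-5-hydroxy-6-methoxy-2-(3,4,5-trimethoxyphenyl)-8aH-chromene-4,8-dione | COc1cc(C2=CC(=O)C3=C(O)C(OC)=C(OC(C)(C)C)C(=O)C3O2)cc(OC)c1OC | intermediate (not isolated)
14 | 7-tert-butoxy-5,8-dihydroxy-6-methoxy-2-(3,4,5-trimethoxyphenyl)-4H-chromen-4-one | COc1cc(-c2cc(=O)c3c(O)c(OC)c(OC(C)(C)C)c(O)c3o2)cc(OC)c1OC | intermediate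
15 | 7-tert-butoxy-5-hydroxy-6,8-dimethoxy-2-(3,4,5-trimethoxyphenyl)-4H-chromen-4-one | COc1cc(-c2cc(=O)c3c(O)c(OC)c(OC(C)(C)C)c(OC)c3o2)cc(OC)c1OC | intermediate
16 | 5,7-dihydroxy-6,8-dimethoxy-2-(3,4,5-trimethoxyphenyl)-4H-chromen-4-one | COc1cc(-c2cc(=O)c3c(O)c(OC)c(O)c(OC)c3o2)cc(OC)c1OC | target

**Step count**

Total steps: 9.
Longest linear sequence: 7 steps (steps 1, 2, 3, 6, 7, 8, 9, from 1 to 16); the squarate branch (steps 4 and 5) joins at step 6.

**Steps most likely to fail**

Step 6. The addition may not discriminate fully between the two carbonyl groups of the unsymmetrical squarate. Part of the material would then carry the tert-butoxy group next to the carbinol and end as the 6-hydroxy-7-methoxy isomer. The fallback removes the regiochemical question with a symmetric diester and differentiates O6 from O7 at the end. It sets out from 6 and returns at 16.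

- The Grignard reagent 10, made from 6 as before, is added to commercial di-tert-butyl squarate (CC(C)(C)OC1=C(OC(C)(C)C)C(=O)C1=O, also available from Ag2C4O4 and tert-butyl chloride) to give racemic 2,3-di-tert-butoxy-4-hydroxy-4-[4-oxo-6-(3,4,5-trimethoxyphenyl)-4H-pyran-3-yl]cyclobut-2-en-1-one F1.
- Thermolysis in degassed toluene as in step 7 should give 6,7-di-tert-butoxy-5,8-dihydroxy-2-(3,4,5-trimethoxyphenyl)-4H-chromen-4-one F2.
- MeI/K2CO3 in acetone should methylate only the unchelated 8-hydroxyl to give 6,7-di-tert-butoxy-5-hydroxy-8-methoxy-2-(3,4,5-trimethoxyphenyl)-4H-chromen-4-one F3.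
- CF3CO2H in CH2Cl2 removes both tert-butyl groups to give 5,6,7-trihydroxy-8-methoxy-2-(3,4,5-trimethoxyphenyl)-4H-chromen-4-one F4.
- Benzyl bromide (1.0 equiv) with K2CO3 in DMF should alkylate the most acidic hydroxyl, the one at C7 para to the carbonyl, to give 7-benzyloxy-5,6-dihydroxy-8-methoxy-2-(3,4,5-trimethoxyphenyl)-4H-chromen-4-one F5.
- MeI (1.1 equiv) with K2CO3 in acetone then methylates the 6-hydroxyl while the 5-hydroxyl stays chelated, giving 7-benzyloxy-5-hydroxy-6,8-dimethoxy-2-(3,4,5-trimethoxyphenyl)-4H-chromen-4-one F6.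
- Hydrogenolysis (H2, Pd/C, ethyl acetate) gives 16.

Step 7. Closure of the dienylketene onto pyranone C6, the electron-poor end of a vinylogous ester, may be slow. Reversible ring opening could then let the free hydroxyl reach the ketene and lactonize, and the electron-rich hydroquinone could be oxidized by traces of air during isolation. The fallback blocks the hydroxyl before the ring expansion, so that lactonization is impossible and the product is a mono-protected hydroquinone. It sets out from 11 and returns at 15.

- N-(trimethylsilyl)imidazole in CH2Cl2 converts 11 into racemic 2-tert-butoxy-3-methoxy-4-[4-oxo-6-(3,4,5-trimethoxyphenyl)-4H-pyran-3-yl]-4-(trimethylsilyloxy)cyclobut-2-en-1-one F7.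
- Thermolysis in degassed toluene, the silyloxy group rotating outward like the hydroxyl, should give 7-tert-butoxy-8-hydroxy-6-methoxy-2-(3,4,5-trimethoxyphenyl)-5-(trimethylsilyloxy)-4H-chromen-4-one F8.
- The crude material is methylated at its only free phenol with MeI/K2CO3 in acetone to give 7-tert-butoxy-6,8-dimethoxy-2-(3,4,5-trimethoxyphenyl)-5-(trimethylsilyloxy)-4H-chromen-4-one F9.
- Work-up with aqueous citric acid in methanol removes the silyl group and gives 15.

Step 5. The strongly acidic half ester may consume the imidate by elimination to 2-methylpropene faster than it is alkylated, and the acid-labile mixed diester may revert while acid is still present. The fallback alkylates a neutral silver salt instead, the method by which tert-butyl squarates are classically made. It sets out from 8 and returns at 9.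

- Treatment of 8 with Ag2O (0.5 equiv) in water and drying gives silver 2-methoxy-3,4-dioxocyclobut-1-en-1-olate F10.
- Stirring F10 with tert-butyl chloride in diethyl ether in the dark, with precipitation of the silver halide as driving force, should give 9.

**Further compounds**

F1 | step 6 | racemic 2,3-di-tert-butoxy-4-hydroxy-4-[4-oxo-6-(3,4,5-trimethoxyphenyl)-4H-pyran-3-yl]cyclobut-2-en-1-one | CC(C)(C)OC1=C(OC(C)(C)C)C(=O)C1(O)c1coc(-c2cc(OC)c(OC)c(OC)c2)cc1=O
F2 | step 6 | 6,7-di-tert-butoxy-5,8-dihydroxy-2-(3,4,5-trimethoxyphenyl)-4H-chromen-4-one | COc1cc(-c2cc(=O)c3c(O)c(OC(C)(C)C)c(OC(C)(C)C)c(O)c3o2)cc(OC)c1OC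
F3 | step 6 | 6,7-di-tert-butoxy-5-hydroxy-8-methoxy-2-(3,4,5-trimethoxyphenyl)-4H-chromen-4-one | COc1cc(-c2cc(=O)c3c(O)c(OC(C)(C)C)c(OC(C)(C)C)c(OC)c3o2)cc(OC)c1OC
F4 | step 6 | 5,6,7-trihydroxy-8-methoxy-2-(3,4,5-trimethoxyphenyl)-4H-chromen-4-one | COc1cc(-c2cc(=O)c3c(O)c(O)c(O)c(OC)c3o2)cc(OC)c1OC
F5 | step 6 | 7-benzyloxy-5,6-dihydroxy-8-methoxy-2-(3,4,5-trimethoxyphenyl)-4H-chromen-4-one | COc1cc(-c2cc(=O)c3c(O)c(O)c(OCc4ccccc4)c(OC)c3o2)cc(OC)c1OC
F6 | step 6 | 7-benzyloxy-5-hydroxy-6,8-dimethoxy-2-(3,4,5-trimethoxyphenyl)-4H-chromen-4-one | COc1cc(-c2cc(=O)c3c(O)c(OC)c(OCc4ccccc4)c(OC)c3o2)cc(OC)c1OC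
F7 | step 7 | racemic 2-tert-butoxy-3-methoxy-4-[4-oxo-6-(3,4,5-trimethoxyphenyl)-4H-pyran-3-yl]-4-(trimethylsilyloxy)cyclobut-2-en-1-one | COC1=C(OC(C)(C)C)C(=O)C1(O[Si](C)(C)C)c1coc(-c2cc(OC)c(OC)c(OC)c2)cc1=O
F8 | step 7 | 7-tert-butoxy-8-hydroxy-6-methoxy-2-(3,4,5-trimethoxyphenyl)-5-(trimethylsilyloxy)-4H-chromen-4-one | COc1cc(-c2cc(=O)c3c(O[Si](C)(C)C)c(OC)c(OC(C)(C)C)c(O)c3o2)cc(OC)c1OC
F9 | step 7 | 7-tert-butoxy-6,8-dimethoxy-2-(3,4,5-trimethoxyphenyl)-5-(trimethylsilyloxy)-4H-chromen-4-one | COc1cc(-c2cc(=O)c3c(O[Si](C)(C)C)c(OC)c(OC(C)(C)C)c(OC)c3o2)cc(OC)c1OC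
F10 | step 5 | silver 2-methoxy-3,4-dioxocyclobut-1-en-1-olate | COC1=C([O-])C(=O)C1=O.[Ag+]
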